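Noon was charged with 4.00 times the starting material of dusk, yet on the same free catalyst it made product at 7.25 × 10⁻⁴ M/min over its whole run, against 6.38 × 10⁻⁴ M/min over the first 40.0 min of dusk: a ratio of 1.14.

| setting | dusk | noon | cedar | oak |
|---|---|---|---|---|
| starting material | 0.050 M | 0.20 M | 0.10 M | 0.10 M |
| free catalyst | 0.50 mM | 0.50 mM | 0.50 mM | 0.50 mM |
| remark | run made earlier | run made earlier |  |  |
| time |  |  | 1.0 h | 2.0 h |

- dusk (time / min: product / %, starting material / %): 12.0: 16, 85; 25.0: 33, 67; 40.0: 51, 51; 50.0: 63, 38; 60.0: 73, 28; 80.0: 89, 11
- noon (time / min: product / %, starting material / %): 6.00: 4, 100; 10.0: 3, 96; 15.0: 6, 93; 25.0: 13, 91; 40.0: 14, 85; 80.0: 29, 72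

(standard deviation of a reading: 1.5 percentage points)



1. which of the two ends with the higher amount of product, in percent of the starting material charged ("neither" if they lie within 2 percentage points) (cedar / oak / neither)
2. product at the end, in percent of the starting material charged, cedar
3. product at the end, in percent of the starting material charged, oak

The rate thus hardly follows the charge, which suggests a zero-order stretch. Take the noon figure as the ceiling rate, the product made per minute by this catalyst charge while starting material stands high. It rests on one reading and carries that reading's scatter.

Cedar and oak differ in time. The ceiling rate held for the whole time gives 43.5% for cedar and 87.0% for oak.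

Dusk objects to such a straight line. Over 80.0 min the ceiling rate gives 0.0580 M of product, more than dusk's charge of 0.050 M, and dusk read 0.0445 M, so it fell 0.0135 M behind the line as its starting material thinned. A saturation law accounts for this: product made, plus a half-saturation amount times the logarithm of charge over what is left, equals ceiling rate times time. Dusk's last readings then give a half-saturation amount of 0.00612 M.

Might noon itself lie below the ceiling? This amount is 4.25% of the starting material in noon's last reading, so by this law noon ran about that share below the ceiling, and the ceiling rate is kept uncorrected.

Solving the law by repeated substitution gives 40.4% for cedar and 77.6% for oak. One doubt remains: oak's 2.0 h runs past the 80.0 min of dusk's last reading, so its figure is the less secure.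

The forecast, saying “This is saturation kinetics”, named oak, with 41% for cedar, higher than this reckoning, and 77% for oak, lower than it.

The flask gives 41.1% for cedar and 76.5% for oak, so oak ends higher. At 2.00 h, oak's catalyst stands 81.4% as catalyst intermediate, the resting state, with 13.7% free and 4.85% dormant.

    catalyst intermediate ⇌ free catalyst + product (K = 0.0740 M, k = 0.0250 /s)
    free catalyst ⇌ dormant form (K = 0.570, k = 1.90 × 10⁻⁴ /s)
    starting material + free catalyst → catalyst intermediate (k = 5.30 /M/s)

Against the ceiling rate, cedar stands 2.4 percentage points behind its straight line and oak 10 points.

Oak read at 30 min is the second case: the ceiling rate gives 21.7%, and the computed reading is 21.0%, with 78.5% of the starting material still there.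

(The numbers in the tables were computed on assumed constants; the scatter is artificial.)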